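**Retrosynthetic overview**
1. Last bond C5–C6: Ni/Cr (Nozaki–Hiyama–Kishi) macrocyclisation of a (Z)-β-iodoacrylate onto a C6 aldehyde; the alkoxide closes onto the cis ester, so the ten-membered carbocycle and the bridging butenolide form together.
2. The C6 aldehyde on C7 comes from an indium Barbier reaction of a 3-(bromomethyl)butenolide (C7 as nucleophile, trans to the C8 chain) with glycolaldehyde, then diol cleavage.
3. The bromomethylbutenolide comes from the α-methylene-γ-butyrolactone (first ring formed), made by catalytic asymmetric 2-(methoxycarbonyl)allylation of a C8 lactol.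
4. The (Z)-iodoacrylate and C3–O come from an enantioselective β-iodo Morita–Baylis–Hillman coupling of a C3 aldehyde with methyl propiolate; the aldehyde comes from hydroformylation of (S)-4-vinylbutyrolactone, itself from asymmetric Rh vinylation of furan-2(5H)-one (sets C10).
5. Ring order: α-methylene lactone (step 6), then carbocycle and butenolide in one operation (step 9).

Assumption: atoms are labelled by germacranolide numbering (C1–C10 ring, C11–C13 methylene lactone, C14 = CH2OH carbon, C15 = butenolide carbonyl); the target is then (3S,6R,7S,8R,10R).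

**Step 1**
Reactants: 1 furan-2(5H)-one; 2 potassium trifluoro(vinyl)borate
Product: 3 (4S)-4-ethenyloxolan-2-one
Conditions: [Rh(cod)2]BF4 (3 mol %), (S)-BINAP (3.3 mol %), toluene/H2O 4:1, 100 °C
Reagents that add atoms: none
Why: Hayashi–Miyaura Rh(I)/BINAP asymmetric 1,4-addition of the vinylboron reagent to the butenolide sets C10 by enantioface-selective insertion into the Rh–vinyl bond; the quadrant model predicts the (S)-lactone from (S)-BINAP (to be confirmed by rotation), which maps onto (10R) of the target.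

**Step 2**
Reactants: 3 (4S)-4-ethenyloxolan-2-one
Product: 4 3-[(3R)-5-oxooxolan-3-yl]propanal
Conditions: Rh(acac)(CO)2 (0.5 mol %), Xantphos (1 mol %), CO/H2 1:1 (10 bar), toluene, 80 °C
Reagents that add atoms: carbon monoxide, [C-]#[O+]
Why: Xantphos-modified Rh hydroformylation is linear-selective for the monosubstituted vinyl group and leaves the lactone and C10 untouched, giving C1–C2–C3 with C3 as the aldehyde.

**Step 3**
Reactants: 4 3-[(3R)-5-oxooxolan-3-yl]propanal; 5 methyl prop-2-ynoate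
Product: 8 methyl (2Z)-2-[(1S)-1-hydroxy-3-[(3R)-5-oxooxolan-3-yl]propyl]-3-iodoprop-2-enoate, via silyl allenoate 6 (not isolated), via TMS ether 7 (not isolated)
Conditions: TMSI (1.2 equiv), (R)-o-tolyl-oxazaborolidinium triflimide (20 mol %), CH2Cl2, −78 °C; then 1 M HCl
Reagents that add atoms: iodotrimethylsilane, C[Si](C)(C)I
Why: Chiral oxazaborolidinium-catalysed three-component β-iodo Morita–Baylis–Hillman coupling, in which TMSI adds to the propiolate to give the β-iodoallenoate that attacks one face of the catalyst-bound aldehyde through its α-carbon, setting (3S) (catalyst antipode chosen accordingly) and giving only the (Z)-iodoacrylate (I cis to CO2Me) needed for the final lactonisation.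

**Step 4**
Reactants: 8 methyl (2Z)-2-[(1S)-1-hydroxy-3-[(3R)-5-oxooxolan-3-yl]propyl]-3-iodoprop-2-enoate
Product: 9 methyl (2Z)-3-iodo-2-[(1S)-1-(2-methylpropanoyloxy)-3-[(3R)-5-oxooxolan-3-yl]propyl]prop-2-enoate
Conditions: (i-PrCO)2O, Sc(OTf)3 (2 mol %), MeCN, 0 °C
Reagents that add atoms: isobutyric anhydride, CC(C)C(=O)OC(=O)C(C)C
Why: Lewis-acid-catalysed acylation of the only free hydroxyl installs the isobutyrate with retention at C3 and avoids nucleophilic amines that would attack the β-iodoacrylate, while C14–O stays masked in the lactone.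

**Step 5**
Reactants: 9 methyl (2Z)-3-iodo-2-[(1S)-1-(2-methylpropanoyloxy)-3-[(3R)-5-oxooxolan-3-yl]propyl]prop-2-enoate
Product: 10 methyl (2Z)-2-[(1S)-3-[(3R)-5-hydroxyoxolan-3-yl]-1-(2-methylpropanoyloxy)propyl]-3-iodoprop-2-enoate
Conditions: Sia2BH (1.5 equiv, from BH3·THF and 2-methylbut-2-ene), THF, 0 °C to rt; then H2O
Reagents that add atoms: none
Why: Chemoselective disiamylborane reduction takes γ-lactones to lactols but does not reduce acyclic esters or hydroborate the hindered electron-poor iodoacrylate, so only C8 reaches the aldehyde oxidation level.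

**Step 6**
Reactants: 10 methyl (2Z)-2-[(1S)-3-[(3R)-5-hydroxyoxolan-3-yl]-1-(2-methylpropanoyloxy)propyl]-3-iodoprop-2-enoate; 11 methyl 2-(bromomethyl)prop-2-enoate
Product: 13 methyl (2Z)-2-[(1S,4R)-4-(hydroxymethyl)-1-(2-methylpropanoyloxy)-5-[(2R)-4-methylidene-5-oxooxolan-2-yl]pentyl]-3-iodoprop-2-enoate, via hydroxy diester 12 (not isolated)
Conditions: CrCl2 (10 mol %, Ni-free), chiral carbazole-bis(oxazoline) ligand (12 mol %), Mn, Cp2ZrCl2, THF, rt; then PPTS, CH2Cl2
Reagents that add atoms: none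
Why: Catalytic asymmetric Nozaki–Hiyama–Kishi-type 2-(alkoxycarbonyl)allylation, in which the lactol reacts through its open hydroxy-aldehyde form and the chiral Cr(III)–allyl adds to one face of C8 under catalyst control (C10 is too remote to interfere; ligand antipode chosen for 8R), after which the γ-hydroxy ester lactonises to the α-methylene-γ-butyrolactone and frees C14–OH.

**Step 7**
Reactants: 13 methyl (2Z)-2-[(1S,4R)-4-(hydroxymethyl)-1-(2-methylpropanoyloxy)-5-[(2R)-4-methylidene-5-oxooxolan-2-yl]pentyl]-3-iodoprop-2-enoate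
Product: 15 methyl (2Z)-2-[(1S,4R)-5-[(2R)-4-(bromomethyl)-5-oxo-2,5-dihydrofuran-2-yl]-4-(hydroxymethyl)-1-(2-methylpropanoyloxy)pentyl]-3-iodoprop-2-enoate, via dibromide 14 (not isolated)
Conditions: Br2, CH2Cl2, −20 °C; then i-Pr2NEt, 0 °C
Reagents that add atoms: bromine, BrBr
Why: Bromine addition to the 1,1-disubstituted acrylate followed by amine dehydrobromination (the classical route to 2-(bromomethyl)acrylates) moves the alkene into the ring and leaves an allylic bromide, while the trisubstituted iodoacrylate is far less reactive towards Br2 and C8 is untouched.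

**Step 8**
Reactants: 15 methyl (2Z)-2-[(1S,4R)-5-[(2R)-4-(bromomethyl)-5-oxo-2,5-dihydrofuran-2-yl]-4-(hydroxymethyl)-1-(2-methylpropanoyloxy)pentyl]-3-iodoprop-2-enoate; 16 glycolaldehyde
Product: 18 methyl (2Z)-2-[(1S,4R)-5-[(2R,3S)-3-formyl-4-methylidene-5-oxooxolan-2-yl]-4-(hydroxymethyl)-1-(2-methylpropanoyloxy)pentyl]-3-iodoprop-2-enoate, via triol 17 (not isolated)
Conditions: In, THF/H2O 1:1, rt; then NaIO4, pH 7 buffer, 0 °C
Reagents that add atoms: none
Why: Indium Barbier allylation in water, where the allylindium from the 3-(bromomethyl)butenolide attacks through its γ-carbon (C7) anti to the C8 side chain, restoring the exocyclic methylene and fixing the trans C7/C8 relationship (7S), and periodate glycol cleavage then removes the extra carbon and unmasks C6 as the aldehyde under neutral conditions.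

**Step 9**
Reactants: 18 methyl (2Z)-2-[(1S,4R)-5-[(2R,3S)-3-formyl-4-methylidene-5-oxooxolan-2-yl]-4-(hydroxymethyl)-1-(2-methylpropanoyloxy)pentyl]-3-iodoprop-2-enoate
Product: 20 (3S,6R,7S,8R,10R)-14-hydroxy-3-(2-methylpropanoyloxy)germacra-4,11(13)-diene-12,8:15,6-diolide (CNP0332805.1), via seco hydroxy ester 19 (not isolated)
Conditions: CrCl2 (10 equiv), NiCl2 (0.1 equiv), THF/DMF 4:1, 4 Å MS, rt, slow addition to 2 mM; aq NH4Cl
Reagents that add atoms: none
Why: Nozaki–Hiyama–Kishi macrocyclisation in which the (Z)-vinylchromium adds to the C6 aldehyde under non-basic conditions to close the ten-membered ring, Felkin–Anh attack anti to the sp2 α-substituent C11 (reinforced by the 1,3-anti preference to the C8 oxygen) is expected to give (6R), and the cis CO2Me traps the chromium alkoxide as the butenolide so that carbocycle and bridging lactone form in one operation.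

**Compound list**
1 | furan-2(5H)-one | O=C1C=CCO1 | starting material
2 | potassium trifluoro(vinyl)borate | C=C[B-](F)(F)F.[K+] | starting material
3 | (4S)-4-ethenyloxolan-2-one | O=C1C[C@@H](C=C)CO1 | intermediate
4 | 3-[(3R)-5-oxooxolan-3-yl]propanal | O=CCC[C@@H]1CC(=O)OC1 | intermediate
5 | methyl prop-2-ynoate | C#CC(=O)OC | starting material
6 | (3-iodo-1-methoxypropa-1,2-dien-1-yl)oxy-trimethylsilane (silyl allenoate) | IC=C=C(OC)O[Si](C)(C)C | intermediate
7 | methyl (2Z)-3-iodo-2-[(1S)-3-[(3R)-5-oxooxolan-3-yl]-1-(trimethylsilyloxy)propyl]prop-2-enoate | COC(=O)/C(=C\I)[C@@H](O[Si](C)(C)C)CC[C@@H]1CC(=O)OC1 | intermediate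
8 | methyl (2Z)-2-[(1S)-1-hydroxy-3-[(3R)-5-oxooxolan-3-yl]propyl]-3-iodoprop-2-enoate | COC(=O)/C(=C\I)[C@@H](O)CC[C@@H]1CC(=O)OC1 | intermediate
9 | methyl (2Z)-3-iodo-2-[(1S)-1-(2-methylpropanoyloxy)-3-[(3R)-5-oxooxolan-3-yl]propyl]prop-2-enoate | COC(=O)/C(=C\I)[C@@H](OC(=O)C(C)C)CC[C@@H]1CC(=O)OC1 | intermediate
10 | methyl (2Z)-2-[(1S)-3-[(3R)-5-hydroxyoxolan-3-yl]-1-(2-methylpropanoyloxy)propyl]-3-iodoprop-2-enoate (lactol, anomer mixture) | COC(=O)/C(=C\I)[C@@H](OC(=O)C(C)C)CC[C@@H]1CC(O)OC1 | intermediate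
11 | methyl 2-(bromomethyl)prop-2-enoate | C=C(CBr)C(=O)OC | starting material
12 | methyl (2Z)-2-[(1S,4R,6R)-6-hydroxy-4-(hydroxymethyl)-8-(methoxycarbonyl)-1-(2-methylpropanoyloxy)non-8-en-1-yl]-3-iodoprop-2-enoate (hydroxy diester) | COC(=O)/C(=C\I)[C@@H](OC(=O)C(C)C)CC[C@@H](CO)C[C@@H](O)CC(=C)C(=O)OC | intermediate
13 | methyl (2Z)-2-[(1S,4R)-4-(hydroxymethyl)-1-(2-methylpropanoyloxy)-5-[(2R)-4-methylidene-5-oxooxolan-2-yl]pentyl]-3-iodoprop-2-enoate | COC(=O)/C(=C\I)[C@@H](OC(=O)C(C)C)CC[C@@H](CO)C[C@@H]1CC(=C)C(=O)O1 | intermediate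
14 | methyl (2Z)-2-[(1S,4R)-5-[(2R)-4-bromo-4-(bromomethyl)-5-oxooxolan-2-yl]-4-(hydroxymethyl)-1-(2-methylpropanoyloxy)pentyl]-3-iodoprop-2-enoate (dibromide, C–Br centre unassigned) | COC(=O)/C(=C\I)[C@@H](OC(=O)C(C)C)CC[C@@H](CO)C[C@@H]1CC(Br)(CBr)C(=O)O1 | intermediate
15 | methyl (2Z)-2-[(1S,4R)-5-[(2R)-4-(bromomethyl)-5-oxo-2,5-dihydrofuran-2-yl]-4-(hydroxymethyl)-1-(2-methylpropanoyloxy)pentyl]-3-iodoprop-2-enoate | COC(=O)/C(=C\I)[C@@H](OC(=O)C(C)C)CC[C@@H](CO)C[C@@H]1C=C(CBr)C(=O)O1 | intermediate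
16 | glycolaldehyde (2-hydroxyacetaldehyde, supplied as its dimer) | OCC=O | starting material
17 | methyl (2Z)-2-[(1S,4R)-5-[(2R,3R)-3-(1,2-dihydroxyethyl)-4-methylidene-5-oxooxolan-2-yl]-4-(hydroxymethyl)-1-(2-methylpropanoyloxy)pentyl]-3-iodoprop-2-enoate (triol, carbinol epimers) | COC(=O)/C(=C\I)[C@@H](OC(=O)C(C)C)CC[C@@H](CO)C[C@H]1OC(=O)C(=C)[C@@H]1C(O)CO | intermediate
18 | methyl (2Z)-2-[(1S,4R)-5-[(2R,3S)-3-formyl-4-methylidene-5-oxooxolan-2-yl]-4-(hydroxymethyl)-1-(2-methylpropanoyloxy)pentyl]-3-iodoprop-2-enoate | COC(=O)/C(=C\I)[C@@H](OC(=O)C(C)C)CC[C@@H](CO)C[C@H]1OC(=O)C(=C)[C@@H]1C=O | intermediate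
19 | seco hydroxy ester of 20: ten-membered ring closed, C6–OH free, C4–CO2Me not yet lactonised, 12,8-lactone in place (3S,6R,7R,8R,10R) | C=C1C(=O)O[C@@H]2C[C@H](CO)CC[C@H](OC(=O)C(C)C)/C(C(=O)OC)=C/[C@@H](O)[C@@H]12 | intermediate
20 | (3S,6R,7S,8R,10R)-14-hydroxy-3-(2-methylpropanoyloxy)germacra-4,11(13)-diene-12,8:15,6-diolide (CNP0332805.1) | C=C1C(=O)O[C@@H]2C[C@H](CO)CC[C@H](OC(=O)C(C)C)C3=C[C@@H](OC3=O)[C@@H]12 | target

**Total step count:** 9
**Longest linear sequence:** 9 (fully linear from 1)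

**Steps most likely to fail**

Step 9 (macrocyclisation). Aldehyde 18 carries an acidic C7–H (α to CHO and allylic to the acrylate) and can epimerise or isomerise into conjugation before the slow ring closure. The ring closure builds an (E)-cyclodecene, and C6 selectivity rests on a Felkin argument.

Step 6 (asymmetric allylation of a lactol). The lactol may react sluggishly under Cr catalysis, the free hydroxyls can interfere with Cp2ZrCl2, and trace Ni would engage the vinyl iodide. The fallback sets out from 10 and 11 and rejoins at 12. Compound 11 is borylated (B2pin2, CuCl cat., KOt-Bu, THF) to the allylboronate F1. Metal-free allylboration of lactol 10 through a closed boron chair, catalysed by a chiral BINOL-phosphoric acid (antipode chosen for 8R, toluene, −30 °C), gives hydroxy diester 12 after aqueous work-up. PPTS then lactonises 12 to 13.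

Step 7 (isomerising bromination). Dehydrobromination of 14 could instead give the exocyclic bromomethylene lactone, or the product bromide could be quaternised by the amine. The fallback sets out from 13 and rejoins at 15. RhCl3·3H2O (cat., EtOH, 70 °C) moves the exocyclic alkene into the ring to give the α-methylbutenolide F2. Wohl–Ziegler bromination of the allylic methyl (NBS, AIBN, PhCF3, 80 °C) then gives 15.

**Further compounds**
F1 | step 6 | methyl 2-[(4,4,5,5-tetramethyl-1,3,2-dioxaborolan-2-yl)methyl]prop-2-enoate | C=C(CB1OC(C)(C)C(C)(C)O1)C(=O)OC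
F2 | step 7 | methyl (2Z)-2-[(1S,4R)-4-(hydroxymethyl)-5-[(2R)-4-methyl-5-oxo-2,5-dihydrofuran-2-yl]-1-(2-methylpropanoyloxy)pentyl]-3-iodoprop-2-enoate | COC(=O)/C(=C\I)[C@@H](OC(=O)C(C)C)CC[C@@H](CO)C[C@@H]1C=C(C)C(=O)O1
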